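**Retrosynthetic overview**

1. The target is an oxolane (O1, C2 bearing the benzofuranyl group, C3 bearing CH2OH, C4 the tertiary carbinol with the guaiacylmethyl group, C5 the CH2) attached to C5 of a 2,3-cis-2,3-dihydrobenzofuran; both phenols travel as benzyl ethers and the benzofuran CH2OH as a pivalate.
2. Key disconnection: oxolane bonds C3–C4 and O1–C5, an asymmetric interrupted Feist–Bénary union of aroylacetate 13 (O1, C2, C3 and the CH2OH carbon) with α-tosyloxy ketone 19 (C4, C5 and the arylmethyl group). The enabling feature is that carbinol C4 lies β to C3, C3 carries a carbon that can sit at the ester level, and O1 bridges C2 and C5, so the oxolane is a reduced 4-hydroxy-4,5-dihydrofuran-3-carboxylate.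
3. Oxolane C2 and C3 follow from a C4–OH-directed syn-hydrogenation of the C2=C3 enol ether, which places aryl, CH2OH and arylmethyl all cis; LiAlH4 and hydrogenolysis finish.
4. Fragment 13: the dihydrobenzofuran ring comes from an enantioselective dirhodium-carbenoid insertion into the benzylic ether C–H of aryldiazoacetate 5 (2,3-cis), starting from methyl 5-iodovanillate. Fragment 19 comes from 4-bromoguaiacol and glycidyl tosylate.
5. Ring order: dihydrobenzofuran (step 3), then the oxolane (step 12, formed as its 4,5-dihydrofuran).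

Key step: step 12

Assumption: the sense of induction of Rh2(S-PTTL)4 (step 3) is taken to give the drawn configurations; if a first run shows the opposite, Rh2(R-PTTL)4 is used instead. The sense of induction in step 12 is not assigned in advance but found in a first run.

**Route**

Step 1
Reactants: 1 methyl 4-hydroxy-3-iodo-5-methoxybenzoate; 2 [4-(benzyloxy)-3-methoxyphenyl]methanol
Product: 3 methyl 4-{[4-(benzyloxy)-3-methoxyphenyl]methoxy}-3-iodo-5-methoxybenzoate
Conditions: PPh3, DIAD, THF, 0 °C to rt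
Reagents that add atoms: none
Why: Mitsunobu etherification of an acidic, hindered phenol with a primary benzylic alcohol should give the aryl benzyl ether without touching the ester or the iodide.

Step 2
Reactants: 3 methyl 4-{[4-(benzyloxy)-3-methoxyphenyl]methoxy}-3-iodo-5-methoxybenzoate; 4 ethyl diazoacetate
Product: 5 methyl 4-{[4-(benzyloxy)-3-methoxyphenyl]methoxy}-3-(1-diazo-2-ethoxy-2-oxoethyl)-5-methoxybenzoate
Conditions: Pd(PPh3)4 (5 mol%), Ag2CO3 (0.5 equiv), Et3N, toluene, rt
Reagents that add atoms: none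
Why: Palladium-catalysed cross-coupling of an aryl iodide with the C–H bond of a diazoacetate (oxidative addition, palladation of the diazo carbon, reductive elimination) should give the aryldiazoacetate with the diazo group intact.

Step 3
Reactants: 5 methyl 4-{[4-(benzyloxy)-3-methoxyphenyl]methoxy}-3-(1-diazo-2-ethoxy-2-oxoethyl)-5-methoxybenzoate
Product: 6 3-ethyl 5-methyl (2R,3S)-2-[4-(benzyloxy)-3-methoxyphenyl]-7-methoxy-2,3-dihydro-1-benzofuran-3,5-dicarboxylate (2,3-cis)
Conditions: Rh2(S-PTTL)4 (1 mol%), toluene, −60 °C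
Reagents that add atoms: none
Why: Intramolecular 1,5 C–H insertion of the donor/acceptor dirhodium carbenoid into the ether-activated benzylic CH2 closes the dihydrobenzofuran; the concerted insertion should place aryl and ester cis, and the chiral carboxylate ligands set the absolute configuration at C2 and C3.

Step 4
Reactants: 6 3-ethyl 5-methyl (2R,3S)-2-[4-(benzyloxy)-3-methoxyphenyl]-7-methoxy-2,3-dihydro-1-benzofuran-3,5-dicarboxylate
Product: 7 [(2R,3R)-2-[4-(benzyloxy)-3-methoxyphenyl]-7-methoxy-2,3-dihydro-1-benzofuran-3,5-diyl]dimethanol (2,3-cis)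
Conditions: LiAlH4, THF, −40 to 0 °C
Reagents that add atoms: none
Why: Hydride reduction of both esters at low temperature should outpace enolisation at C3, so the cis relationship is kept (the C3 descriptor changes only because the priorities change).

Step 5
Reactants: 7 [(2R,3R)-2-[4-(benzyloxy)-3-methoxyphenyl]-7-methoxy-2,3-dihydro-1-benzofuran-3,5-diyl]dimethanol
Product: 8 (2R,3R)-2-[4-(benzyloxy)-3-methoxyphenyl]-3-(hydroxymethyl)-7-methoxy-2,3-dihydro-1-benzofuran-5-carbaldehyde
Conditions: MnO2, CH2Cl2, rt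
Reagents that add atoms: none
Why: MnO2 oxidises the benzylic alcohol chemoselectively and should leave the aliphatic primary alcohol untouched under neutral conditions.

Step 6
Reactants: 8 (2R,3R)-2-[4-(benzyloxy)-3-methoxyphenyl]-3-(hydroxymethyl)-7-methoxy-2,3-dihydro-1-benzofuran-5-carbaldehyde
Product: 9 [(2R,3R)-2-[4-(benzyloxy)-3-methoxyphenyl]-5-formyl-7-methoxy-2,3-dihydro-1-benzofuran-3-yl]methyl 2,2-dimethylpropanoate
Conditions: pivaloyl chloride, pyridine, DMAP (cat.), CH2Cl2, 0 °C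
Reagents that add atoms: pivaloyl chloride CC(C)(C)C(Cl)=O
Why: Acylation gives a pivalate that should survive the enolate, oxidation and amine-base steps and is removed later by the LiAlH4 of step 14.

Step 7
Reactants: 9 [(2R,3R)-2-[4-(benzyloxy)-3-methoxyphenyl]-5-formyl-7-methoxy-2,3-dihydro-1-benzofuran-3-yl]methyl 2,2-dimethylpropanoate; 10 methyl acetate
Product: 12 methyl 3-[(2R,3R)-2-[4-(benzyloxy)-3-methoxyphenyl]-3-{[(2,2-dimethylpropanoyl)oxy]methyl}-7-methoxy-2,3-dihydro-1-benzofuran-5-yl]-3-hydroxypropanoate (both carbinol epimers), via lithium ester enolate 11 (not isolated)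
Conditions: LDA, 10, THF, −78 °C; then 9; NH4Cl aq.
Reagents that add atoms: none
Why: Aldol addition of the lithium enolate of methyl acetate to the aryl aldehyde at −78 °C should be much faster than attack on the hindered pivalate; the new carbinol centre is oxidised away in step 8.

Step 8
Reactants: 12 methyl 3-[(2R,3R)-2-[4-(benzyloxy)-3-methoxyphenyl]-3-{[(2,2-dimethylpropanoyl)oxy]methyl}-7-methoxy-2,3-dihydro-1-benzofuran-5-yl]-3-hydroxypropanoate
Product: 13 methyl 3-[(2R,3R)-2-[4-(benzyloxy)-3-methoxyphenyl]-3-{[(2,2-dimethylpropanoyl)oxy]methyl}-7-methoxy-2,3-dihydro-1-benzofuran-5-yl]-3-oxopropanoate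
Conditions: DMP, NaHCO3, CH2Cl2, rt
Reagents that add atoms: none
Why: Buffered periodinane oxidation of the β-hydroxy ester should give the aroylacetate without acid exposure of the cis-dihydrobenzofuran.

Step 9
Reactants: 14 4-bromo-2-methoxyphenol
Product: 15 1-(benzyloxy)-4-bromo-2-methoxybenzene
Conditions: benzyl bromide, K2CO3, DMF, rt
Reagents that add atoms: benzyl bromide BrCc1ccccc1
Why: Williamson etherification of the phenol.

Step 10
Reactants: 15 1-(benzyloxy)-4-bromo-2-methoxybenzene; 16 oxiran-2-ylmethyl 4-methylbenzenesulfonate (racemic glycidyl tosylate)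
Product: 18 3-[4-(benzyloxy)-3-methoxyphenyl]-2-hydroxypropyl 4-methylbenzenesulfonate (racemic), via aryl Grignard reagent 17 (not isolated)
Conditions: Mg, THF, rt; then CuI (10 mol%), 16, THF, −40 °C; NH4Cl aq.
Reagents that add atoms: none
Why: Copper-catalysed opening of the epoxide at its terminal carbon by the aryl Grignard reagent should be faster at low temperature than displacement of the tosylate.

Step 11
Reactants: 18 3-[4-(benzyloxy)-3-methoxyphenyl]-2-hydroxypropyl 4-methylbenzenesulfonate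
Product: 19 3-[4-(benzyloxy)-3-methoxyphenyl]-2-oxopropyl 4-methylbenzenesulfonate
Conditions: DMP, NaHCO3, CH2Cl2, rt
Reagents that add atoms: none
Why: Periodinane oxidation of the secondary alcohol should give the α-tosyloxy ketone and removes the racemic centre.

Step 12
Reactants: 13 methyl 3-[(2R,3R)-2-[4-(benzyloxy)-3-methoxyphenyl]-3-{[(2,2-dimethylpropanoyl)oxy]methyl}-7-methoxy-2,3-dihydro-1-benzofuran-5-yl]-3-oxopropanoate; 19 3-[4-(benzyloxy)-3-methoxyphenyl]-2-oxopropyl 4-methylbenzenesulfonate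
Product: 21 methyl (4S)-4-{[4-(benzyloxy)-3-methoxyphenyl]methyl}-2-[(2R,3R)-2-[4-(benzyloxy)-3-methoxyphenyl]-3-{[(2,2-dimethylpropanoyl)oxy]methyl}-7-methoxy-2,3-dihydro-1-benzofuran-5-yl]-4-hydroxy-4,5-dihydrofuran-3-carboxylate, via aldol adduct 20 (not isolated)
Conditions: (DHQ)2PYR or (DHQD)2PYR (10 mol%, whichever pseudoenantiomer delivers (4S)-21), 1,8-bis(dimethylamino)naphthalene (1.1 equiv), THF, −40 to −20 °C; pH 7 buffer work-up
Reagents that add atoms: none
Why: Proposed new method: the cinchona amine, regenerated by the stoichiometric naphthalene diamine base, turns aroylacetate 13 into a chiral ammonium enolate whose carbon C3 adds to the ketone carbonyl of 19 (aldol, C3–C4 bond) to give aldolate 20, and the enol oxygen O1 of the aryl ketone then displaces the primary tosylate at C5 in a 5-exo-tet O-alkylation that closes the 4,5-dihydrofuran (the future oxolane) and makes the reversible aldol irreversible. The closest known reaction type is the cinchona-catalysed asymmetric interrupted Feist–Bénary reaction of 1,3-dicarbonyl compounds with bromopyruvates and with α-tosyloxy aryl ketones; new here are a dialkyl α-tosyloxy ketone flanked by two methylene groups and an acyclic aroylacetate as the nucleophile. The only new stereocentre, C4, is set in the aldol event under catalyst control: the protonated quinuclidine hydrogen-bonds the ketone oxygen and the ion pair has to distinguish the polar CH2OTs arm from the arylmethyl arm, while the remote benzofuran centres exert no influence, so either pseudoenantiomeric catalyst can be used. The step needs aldol plus O-alkylation instead of direct SN2 C-alkylation at C5, and it must stop before dehydration to the furan. The tosylate leaving group, the non-nucleophilic amine bases, the low temperature and a non-acidic work-up are chosen to secure this. One operation thus joins the two halves of the molecule, forms C3–C4 and O1–C5, and lays down the complete carbon and oxygen pattern of the oxolane with its quaternary carbinol.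

Step 13
Reactants: 21 methyl (4S)-4-{[4-(benzyloxy)-3-methoxyphenyl]methyl}-2-[(2R,3R)-2-[4-(benzyloxy)-3-methoxyphenyl]-3-{[(2,2-dimethylpropanoyl)oxy]methyl}-7-methoxy-2,3-dihydro-1-benzofuran-5-yl]-4-hydroxy-4,5-dihydrofuran-3-carboxylate
Product: 22 methyl (2R,3R,4S)-4-{[4-(benzyloxy)-3-methoxyphenyl]methyl}-2-[(2R,3R)-2-[4-(benzyloxy)-3-methoxyphenyl]-3-{[(2,2-dimethylpropanoyl)oxy]methyl}-7-methoxy-2,3-dihydro-1-benzofuran-5-yl]-4-hydroxyoxolane-3-carboxylate
Conditions: [Ir(cod)(PCy3)(py)]PF6 (10 mol%), H2 (50 bar), CH2Cl2, rt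
Reagents that add atoms: none
Why: Hydroxyl-directed homogeneous hydrogenation: the tertiary C4–OH binds the cationic iridium and both hydrogens should be delivered to the tetrasubstituted C2=C3 bond from the OH face (also the face away from the arylmethyl group), which sets oxolane C2 and C3 with aryl, ester and arylmethyl all cis; benzyl ethers are not cleaved by this catalyst.

Step 14
Reactants: 22 methyl (2R,3R,4S)-4-{[4-(benzyloxy)-3-methoxyphenyl]methyl}-2-[(2R,3R)-2-[4-(benzyloxy)-3-methoxyphenyl]-3-{[(2,2-dimethylpropanoyl)oxy]methyl}-7-methoxy-2,3-dihydro-1-benzofuran-5-yl]-4-hydroxyoxolane-3-carboxylate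
Product: 23 (3S,4R,5R)-3-{[4-(benzyloxy)-3-methoxyphenyl]methyl}-5-[(2R,3R)-2-[4-(benzyloxy)-3-methoxyphenyl]-3-(hydroxymethyl)-7-methoxy-2,3-dihydro-1-benzofuran-5-yl]-4-(hydroxymethyl)oxolan-3-ol
Conditions: LiAlH4, THF, −20 to 0 °C
Reagents that add atoms: none
Why: Hydride reduction converts the methyl ester into the CH2OH group and cleaves the pivalate in the same operation; at low temperature reduction should outrun retro-aldol opening of the β-hydroxy ester.

Step 15
Reactants: 23 (3S,4R,5R)-3-{[4-(benzyloxy)-3-methoxyphenyl]methyl}-5-[(2R,3R)-2-[4-(benzyloxy)-3-methoxyphenyl]-3-(hydroxymethyl)-7-methoxy-2,3-dihydro-1-benzofuran-5-yl]-4-(hydroxymethyl)oxolan-3-ol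
Product: 24 (3S,4R,5R)-5-[(2R,3R)-2-(4-hydroxy-3-methoxyphenyl)-3-(hydroxymethyl)-7-methoxy-2,3-dihydro-1-benzofuran-5-yl]-3-[(4-hydroxy-3-methoxyphenyl)methyl]-4-(hydroxymethyl)oxolan-3-ol (CNP0284796.1)
Conditions: H2 (1 atm), Pd/C, EtOAc/MeOH, rt, stopped at full conversion
Reagents that add atoms: none
Why: Hydrogenolysis of the two phenolic benzyl ethers under neutral conditions should be much faster than cleavage of the cyclic benzylic ethers and exposes no acid that could epimerise the two cis-2-aryl centres.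

**Compound list**

1 | methyl 4-hydroxy-3-iodo-5-methoxybenzoate (methyl 5-iodovanillate) | COC(=O)c1cc(I)c(O)c(OC)c1 | starting material
2 | [4-(benzyloxy)-3-methoxyphenyl]methanol | COc1cc(CO)ccc1OCc1ccccc1 | starting material
3 | methyl 4-{[4-(benzyloxy)-3-methoxyphenyl]methoxy}-3-iodo-5-methoxybenzoate | COC(=O)c1cc(I)c(OCc2ccc(OCc3ccccc3)c(OC)c2)c(OC)c1 | intermediate
4 | ethyl diazoacetate | CCOC(=O)C=[N+]=[N-] | starting material
5 | methyl 4-{[4-(benzyloxy)-3-methoxyphenyl]methoxy}-3-(1-diazo-2-ethoxy-2-oxoethyl)-5-methoxybenzoate | CCOC(=O)C(=[N+]=[N-])c1cc(C(=O)OC)cc(OC)c1OCc1ccc(OCc2ccccc2)c(OC)c1 | intermediate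
6 | 3-ethyl 5-methyl (2R,3S)-2-[4-(benzyloxy)-3-methoxyphenyl]-7-methoxy-2,3-dihydro-1-benzofuran-3,5-dicarboxylate (2,3-cis) | COC(=O)c1cc(OC)c2c(c1)[C@H](C(=O)OCC)[C@H](c1ccc(OCc3ccccc3)c(OC)c1)O2 | intermediate
7 | [(2R,3R)-2-[4-(benzyloxy)-3-methoxyphenyl]-7-methoxy-2,3-dihydro-1-benzofuran-3,5-diyl]dimethanol (2,3-cis) | OCc1cc(OC)c2c(c1)[C@H](CO)[C@H](c1ccc(OCc3ccccc3)c(OC)c1)O2 | intermediate
8 | (2R,3R)-2-[4-(benzyloxy)-3-methoxyphenyl]-3-(hydroxymethyl)-7-methoxy-2,3-dihydro-1-benzofuran-5-carbaldehyde | O=Cc1cc(OC)c2c(c1)[C@H](CO)[C@H](c1ccc(OCc3ccccc3)c(OC)c1)O2 | intermediate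
9 | [(2R,3R)-2-[4-(benzyloxy)-3-methoxyphenyl]-5-formyl-7-methoxy-2,3-dihydro-1-benzofuran-3-yl]methyl 2,2-dimethylpropanoate | O=Cc1cc(OC)c2c(c1)[C@H](COC(=O)C(C)(C)C)[C@H](c1ccc(OCc3ccccc3)c(OC)c1)O2 | intermediate
10 | methyl acetate | COC(C)=O | starting material
11 | lithium 1-methoxyethen-1-olate (lithium enolate of methyl acetate) | [Li+].[O-]C(=C)OC | intermediate (not isolated)
12 | methyl 3-[(2R,3R)-2-[4-(benzyloxy)-3-methoxyphenyl]-3-{[(2,2-dimethylpropanoyl)oxy]methyl}-7-methoxy-2,3-dihydro-1-benzofuran-5-yl]-3-hydroxypropanoate (both carbinol epimers) | COC(=O)CC(O)c1cc(OC)c2c(c1)[C@H](COC(=O)C(C)(C)C)[C@H](c1ccc(OCc3ccccc3)c(OC)c1)O2 | intermediate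
13 | methyl 3-[(2R,3R)-2-[4-(benzyloxy)-3-methoxyphenyl]-3-{[(2,2-dimethylpropanoyl)oxy]methyl}-7-methoxy-2,3-dihydro-1-benzofuran-5-yl]-3-oxopropanoate | COC(=O)CC(=O)c1cc(OC)c2c(c1)[C@H](COC(=O)C(C)(C)C)[C@H](c1ccc(OCc3ccccc3)c(OC)c1)O2 | intermediate
14 | 4-bromo-2-methoxyphenol | COc1cc(Br)ccc1O | starting material
15 | 1-(benzyloxy)-4-bromo-2-methoxybenzene | COc1cc(Br)ccc1OCc1ccccc1 | intermediate
16 | oxiran-2-ylmethyl 4-methylbenzenesulfonate (racemic glycidyl tosylate) | Cc1ccc(cc1)S(=O)(=O)OCC1CO1 | starting material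
17 | [4-(benzyloxy)-3-methoxyphenyl]magnesium bromide | COc1cc([Mg]Br)ccc1OCc1ccccc1 | intermediate (not isolated)
18 | 3-[4-(benzyloxy)-3-methoxyphenyl]-2-hydroxypropyl 4-methylbenzenesulfonate (racemic) | COc1cc(CC(O)COS(=O)(=O)c2ccc(C)cc2)ccc1OCc1ccccc1 | intermediate
19 | 3-[4-(benzyloxy)-3-methoxyphenyl]-2-oxopropyl 4-methylbenzenesulfonate | COc1cc(CC(=O)COS(=O)(=O)c2ccc(C)cc2)ccc1OCc1ccccc1 | intermediate
20 | methyl (3S)-3-{[4-(benzyloxy)-3-methoxyphenyl]methyl}-2-{(2R,3R)-2-[4-(benzyloxy)-3-methoxyphenyl]-3-{[(2,2-dimethylpropanoyl)oxy]methyl}-7-methoxy-2,3-dihydro-1-benzofuran-5-carbonyl}-3-hydroxy-4-[(4-methylbenzenesulfonyl)oxy]butanoate (aldol adduct, C2 of the butanoate not defined) | COc1cc(C[C@@](O)(COS(=O)(=O)c2ccc(C)cc2)C(C(=O)OC)C(=O)c2cc(OC)c3c(c2)[C@H](COC(=O)C(C)(C)C)[C@H](c2ccc(OCc4ccccc4)c(OC)c2)O3)ccc1OCc1ccccc1 | intermediate (not isolated)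
21 | methyl (4S)-4-{[4-(benzyloxy)-3-methoxyphenyl]methyl}-2-[(2R,3R)-2-[4-(benzyloxy)-3-methoxyphenyl]-3-{[(2,2-dimethylpropanoyl)oxy]methyl}-7-methoxy-2,3-dihydro-1-benzofuran-5-yl]-4-hydroxy-4,5-dihydrofuran-3-carboxylate | COc1cc(C[C@@]2(O)COC(c3cc(OC)c4c(c3)[C@H](COC(=O)C(C)(C)C)[C@H](c3ccc(OCc5ccccc5)c(OC)c3)O4)=C2C(=O)OC)ccc1OCc1ccccc1 | intermediate
22 | methyl (2R,3R,4S)-4-{[4-(benzyloxy)-3-methoxyphenyl]methyl}-2-[(2R,3R)-2-[4-(benzyloxy)-3-methoxyphenyl]-3-{[(2,2-dimethylpropanoyl)oxy]methyl}-7-methoxy-2,3-dihydro-1-benzofuran-5-yl]-4-hydroxyoxolane-3-carboxylate | COc1cc(C[C@@]2(O)CO[C@@H](c3cc(OC)c4c(c3)[C@H](COC(=O)C(C)(C)C)[C@H](c3ccc(OCc5ccccc5)c(OC)c3)O4)[C@H]2C(=O)OC)ccc1OCc1ccccc1 | intermediate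
23 | (3S,4R,5R)-3-{[4-(benzyloxy)-3-methoxyphenyl]methyl}-5-[(2R,3R)-2-[4-(benzyloxy)-3-methoxyphenyl]-3-(hydroxymethyl)-7-methoxy-2,3-dihydro-1-benzofuran-5-yl]-4-(hydroxymethyl)oxolan-3-ol | COc1cc(C[C@@]2(O)CO[C@@H](c3cc(OC)c4c(c3)[C@H](CO)[C@H](c3ccc(OCc5ccccc5)c(OC)c3)O4)[C@H]2CO)ccc1OCc1ccccc1 | intermediate
24 | (3S,4R,5R)-5-[(2R,3R)-2-(4-hydroxy-3-methoxyphenyl)-3-(hydroxymethyl)-7-methoxy-2,3-dihydro-1-benzofuran-5-yl]-3-[(4-hydroxy-3-methoxyphenyl)methyl]-4-(hydroxymethyl)oxolan-3-ol | COc1cc(C[C@@]2(O)CO[C@@H](c3cc(OC)c4c(c3)[C@H](CO)[C@H](c3ccc(O)c(OC)c3)O4)[C@H]2CO)ccc1O | target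

**Step count and risks**

Total steps: 15. Longest linear sequence: 12 steps (steps 1–8, then 12–15); fragment 19 takes 3 steps (9–11).

Steps most likely to fail:

Step 12 (proposed method). The catalyst may discriminate poorly between the two methylene arms of the ketone, giving low selectivity at C4. Direct SN2 C-alkylation of the enolate at the tosylate carbon may compete, and the adduct may lose water to the furan. The fallback uses known chemistry, sets out from 13 and returns at 21. Compound 13 is combined with ethyl 3-bromo-2-oxopropanoate under the same cinchona amine and naphthalene diamine conditions, here with whichever pseudoenantiomer leads to the 4S product; this is the activated-ketone case for which the asymmetric interrupted Feist–Bénary reaction is established, and it should give the hydroxy diester F1 with C4 set. NaBH4 in EtOH at 0 °C reduces only the α-hydroxy ester and gives the diol F2. TsCl in pyridine sulfonylates the primary hydroxyl to the tosylate F3, and DBU in CH2Cl2 closes the spiro-epoxide F4 with the C4–O bond untouched. Grignard reagent 17 with CuI (10 mol%) in THF at −40 °C then opens F4 at its CH2 carbon and delivers 21 with the arylmethyl group installed last.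

Step 13. The tetrasubstituted, ester-conjugated enol ether may not turn over, or acidic iridium hydride species may trigger loss of water and aromatisation to the furan. The fallback sets out from 21 and returns at 23, and reverses the order of reduction. DIBAL-H in CH2Cl2 at −78 °C reduces the conjugated ester to the allylic alcohol and removes the pivalate, giving the triol F5. Its alkene is now an electron-rich enol ether flanked by two hydroxyls, and it is hydrogenated with the less acidic cationic rhodium catalyst [Rh(nbd)(dppb)]BF4 under H2 (70 bar) in CH2Cl2, where chelation by the C4–OH and the allylic CH2OH should again direct addition to the OH face and give 23.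

Step 2. Loss of dinitrogen and carbene dimerisation may outrun the cross-coupling at the ortho-alkoxylated, electron-rich iodide. The fallback sets out from 3 and returns at 5, building the arylacetate first and introducing the diazo group afterwards. CuI with 2-picolinic acid and Cs2CO3 in dioxane couples 3 with diethyl malonate to the aryl malonate F6. Krapcho dealkoxycarbonylation (LiCl, wet DMSO, 130 °C) gives the arylacetate F7. Regitz diazo transfer with 4-acetamidobenzenesulfonyl azide and DBU in MeCN then gives 5.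

Further compounds

F1 | step 12 | 4-ethyl 3-methyl (4S)-2-[(2R,3R)-2-[4-(benzyloxy)-3-methoxyphenyl]-3-{[(2,2-dimethylpropanoyl)oxy]methyl}-7-methoxy-2,3-dihydro-1-benzofuran-5-yl]-4-hydroxy-4,5-dihydrofuran-3,4-dicarboxylate | CCOC(=O)[C@@]2(O)COC(c3cc(OC)c4c(c3)[C@H](COC(=O)C(C)(C)C)[C@H](c3ccc(OCc5ccccc5)c(OC)c3)O4)=C2C(=O)OC
F2 | step 12 | methyl (4R)-2-[(2R,3R)-2-[4-(benzyloxy)-3-methoxyphenyl]-3-{[(2,2-dimethylpropanoyl)oxy]methyl}-7-methoxy-2,3-dihydro-1-benzofuran-5-yl]-4-hydroxy-4-(hydroxymethyl)-4,5-dihydrofuran-3-carboxylate | OC[C@@]2(O)COC(c3cc(OC)c4c(c3)[C@H](COC(=O)C(C)(C)C)[C@H](c3ccc(OCc5ccccc5)c(OC)c3)O4)=C2C(=O)OC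
F3 | step 12 | methyl (4S)-2-[(2R,3R)-2-[4-(benzyloxy)-3-methoxyphenyl]-3-{[(2,2-dimethylpropanoyl)oxy]methyl}-7-methoxy-2,3-dihydro-1-benzofuran-5-yl]-4-hydroxy-4-{[(4-methylbenzenesulfonyl)oxy]methyl}-4,5-dihydrofuran-3-carboxylate | Cc1ccc(S(=O)(=O)OC[C@@]2(O)COC(c3cc(OC)c4c(c3)[C@H](COC(=O)C(C)(C)C)[C@H](c3ccc(OCc5ccccc5)c(OC)c3)O4)=C2C(=O)OC)cc1
F4 | step 12 | methyl (3R)-6-[(2R,3R)-2-[4-(benzyloxy)-3-methoxyphenyl]-3-{[(2,2-dimethylpropanoyl)oxy]methyl}-7-methoxy-2,3-dihydro-1-benzofuran-5-yl]-1,5-dioxaspiro[2.4]hept-6-ene-7-carboxylate | C1O[C@@]12COC(c3cc(OC)c4c(c3)[C@H](COC(=O)C(C)(C)C)[C@H](c3ccc(OCc5ccccc5)c(OC)c3)O4)=C2C(=O)OC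
F5 | step 13 | (3S)-3-{[4-(benzyloxy)-3-methoxyphenyl]methyl}-5-[(2R,3R)-2-[4-(benzyloxy)-3-methoxyphenyl]-3-(hydroxymethyl)-7-methoxy-2,3-dihydro-1-benzofuran-5-yl]-4-(hydroxymethyl)-2,3-dihydrofuran-3-ol | COc1cc(C[C@@]2(O)COC(c3cc(OC)c4c(c3)[C@H](CO)[C@H](c3ccc(OCc5ccccc5)c(OC)c3)O4)=C2CO)ccc1OCc1ccccc1
F6 | step 2 | diethyl 2-(2-{[4-(benzyloxy)-3-methoxyphenyl]methoxy}-3-methoxy-5-(methoxycarbonyl)phenyl)propanedioate | CCOC(=O)C(C(=O)OCC)c1cc(C(=O)OC)cc(OC)c1OCc1ccc(OCc2ccccc2)c(OC)c1
F7 | step 2 | methyl 4-{[4-(benzyloxy)-3-methoxyphenyl]methoxy}-3-(2-ethoxy-2-oxoethyl)-5-methoxybenzoate | CCOC(=O)Cc1cc(C(=O)OC)cc(OC)c1OCc1ccc(OCc2ccccc2)c(OC)c1
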